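The L left at the last reading of the midnight run, 0.0292 M at 30.0 min, is what I start from, together with the X left beside it, 0.113 M. I must decide whether the next run gets 0.100 M of L, as in oak, or 0.150 M, as in birch.

| setting | noon | midnight | oak | birch |
|---|---|---|---|---|
| J | 0.15 M | 0.10 M | 0.10 M | 0.10 M |
| L | 0.10 M | 0.10 M | 0.100 M | 0.150 M |
| X | 0.25 M | 0.12 M | 0.250 M | 0.250 M |
| remark | run made earlier | run made earlier |  |  |
| time |  |  | 50 min | 50 min |

| run | time / min | G / % | D / % | J / % | E / % |
|---|---|---|---|---|---|
| noon | 2.50 | 0.3 | 4.9 | 85.5 | 8.0 |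
| noon | 6.00 | 3.7 | 7.0 | 71.6 | 19.8 |
| noon | 12.0 | 5.9 | 6.0 | 50.9 | 36.3 |
| noon | 30.0 | 16.6 | 7.0 | 16.6 | 60.5 |
| midnight | 2.50 | 2.4 | 4.6 | 86.3 | 7.7 |
| midnight | 6.00 | 2.5 | 5.4 | 71.5 | 21.6 |
| midnight | 12.0 | 4.1 | 6.8 | 51.1 | 41.7 |
| midnight | 30.0 | 7.1 | 4.2 | 17.9 | 70.8 |

(readings scatter by 1 percentage point)

* which of these there is most of at the end, counted by the J in it, oak (J / E / D / G)
* which of these there is most of at the end, counted by the J in it, birch (J / E / D / G)
* how much there is at the end of the one of these that leads, in percent of the J charged: oak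
* how much there is at the end of the one of these that leads, in percent of the J charged: birch

Follow one molecule of D to the fork, where it goes to E with L or to G with X. If its chances stand as S·cL to cX, then whatever the charges and the time, the leftovers obey

S = ln[cL(start)/cL(now)] / ln[cX(start)/cX(now)]

Each E uses one L and each G one X, with E read together with its Z. The last readings give

noon: S = 22.7
midnight: S = 20.2

I carry their mean, 21.4, as the fork number, the selectivity factor of L over X.

J falls alike in both runs, so its last readings give 0.0586 min⁻¹. That leaves 5.35% of J at 50 min, and 0.0947 M has passed on in either flask.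

I guess the L left, get G from the rule, take E as the rest, and go round once more:

oak, guess 0.0250 M: E = 0.0790 M, then E = 0.0771 M, or 77.1%
birch, guess 0.0750 M: E = 0.0867 M, then E = 0.0848 M, or 84.8%

Whatever D still holds at the end comes off both figures. The extra L buys 7.7 percentage points, which is more than the scatter of 1 point, so I charge birch.

The forecast, 75% of E in oak and 84% in birch, lies below my figures and rests on "The partition E/G follows" the ratio of the two steps.

E leads in both flasks, with 75.7% in oak and 83.6% in birch, a gain of 7.9 points.

J → D (k = 0.0571 min⁻¹); L + D → E (k = 7.83 L mol⁻¹ min⁻¹); X + D → G (k = 0.393 L mol⁻¹ min⁻¹); Z ⇌ E, rate k4*(cs4 - [E]) while solid is left; crystals form when [E] > cs4 (solubility = 40.0 mM, k = 3.04 min⁻¹) At 11.2 min in birch, D goes to E at 8.9 times its rate to G, and the leftovers of birch, 44% of its L and 96% of its X, give S = 20.1. A neighbour of birch charged with 0.037 M of L has G leading at 50.5%, with 1.1% of its L and 80% of its X left, and there S = 19.9.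

Readings and results are calculated with made-up constants; the scatter is artificial.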